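**Retrosynthetic overview**
1. Target 29 ⇐ CBS reduction of enone 28 (sets C1) ⇐ ten-membered carbocycle, closed last by a Nozaki–Hiyama–Kishi C1–C10 coupling of bromo aldehyde 25.
2. 25 ⇐ angeloylation at O6 and hydroxyl-directed C4–C5 epoxidation of allylic alcohol 18.
3. Key disconnection C6–C7: intermolecular Zn Barbier allylation of enal 8 (C1–C6, C15) with bromomethyl butenolide 16 (C7–C14). It creates the α-methylene-γ-butyrolactone and the C6 and C7 stereocentres.
4. 16 ⇐ RCM of a 2-(bromomethyl)acrylate ⇐ crotonaldehyde + 2,3-dibromopropene (Sharpless kinetic resolution sets C8); 8 ⇐ geranyl acetate.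
5. Ring order: butenolide (RCM) → oxirane → ten-membered carbocycle (NHK).

Assumption: the SMILES is read as (1S,4R,5R,6S,7R,8S) in germacrane numbering (C1 carbinol, C4/C5 trans-oxirane, C6 angelate, C7/C8 trans-lactone, C10=C14, C11=C13); these locants are used throughout.

**Fragment A (C1–C6, C15)**

Step 1
Reactants: 1 geranyl acetate
Product: 2 (2E)-5-(3,3-dimethyloxiran-2-yl)-3-methylpent-2-en-1-yl acetate (racemic)
Conditions: mCPBA (1.0 equiv), CH2Cl2, 0 °C
Reagents that add atoms: 3-chloroperoxybenzoic acid, O=C(OO)c1cccc(Cl)c1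
Why: Prilezhaev epoxidation; the electron-rich distal trisubstituted alkene reacts faster than the alkene deactivated by the allylic acetate, and the racemic centre is destroyed in step 2.

Step 2
Reactants: 2 (2E)-5-(3,3-dimethyloxiran-2-yl)-3-methylpent-2-en-1-yl acetate
Product: 4 (2E)-3-methyl-6-oxohex-2-en-1-yl acetate, via vicinal diol 3 (not isolated)
Conditions: H5IO6 (1.1 equiv), THF/H2O, 0 °C
Reagents that add atoms: water, O
Why: Acidic epoxide hydrolysis to diol 3 followed by Malaprade glycol cleavage releases acetone and leaves the aldehyde carbon that becomes C1.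

Step 3
Reactants: 4 (2E)-3-methyl-6-oxohex-2-en-1-yl acetate
Product: 5 (2E)-6-hydroxy-3-methylhex-2-en-1-yl acetate
Conditions: NaBH4, MeOH, 0 °C, 15 min
Reagents that add atoms: none
Why: Chemoselective borohydride reduction of the aldehyde; the acetate survives brief exposure at 0 °C.

Step 4
Reactants: 5 (2E)-6-hydroxy-3-methylhex-2-en-1-yl acetate
Product: 6 (2E)-6-{[tert-butyl(dimethyl)silyl]oxy}-3-methylhex-2-en-1-yl acetate
Conditions: TBSCl, imidazole, DMF, rt
Reagents that add atoms: tert-butyldimethylsilyl chloride, CC(C)(C)[Si](C)(C)Cl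
Why: Standard silylation of the primary alcohol, which masks C1–OH until the ring closure.

Step 5
Reactants: 6 (2E)-6-{[tert-butyl(dimethyl)silyl]oxy}-3-methylhex-2-en-1-yl acetate
Product: 7 (2E)-6-{[tert-butyl(dimethyl)silyl]oxy}-3-methylhex-2-en-1-ol
Conditions: K2CO3 (cat.), MeOH, rt
Reagents that add atoms: none
Why: Base-catalysed transesterification (methanolysis) of the acetate; the primary TBS ether is stable.

Step 6
Reactants: 7 (2E)-6-{[tert-butyl(dimethyl)silyl]oxy}-3-methylhex-2-en-1-ol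
Product: 8 (2E)-6-{[tert-butyl(dimethyl)silyl]oxy}-3-methylhex-2-enal
Conditions: MnO2 (excess), CH2Cl2, rt
Reagents that add atoms: none
Why: Allylic oxidation with MnO2 is selective for the allylic alcohol and keeps the E geometry (the future C4=C5).

**Fragment B (C7–C14)**

Step 7
Reactants: 9 (E)-crotonaldehyde; 10 2,3-dibromopropene
Product: 12 rac-(5E)-2-bromohepta-1,5-dien-4-ol, via bis(2-bromoallyl)tin dibromide 11 (not isolated)
Conditions: Sn powder, HBr (cat.), Et2O/H2O, rt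
Reagents that add atoms: tin, [Sn]
Why: Barbier-type carbonyl allylation; tin inserts only into the allylic C–Br bond and the allyltin adds 1,2 to the enal (zinc is avoided because it eliminates to allene).

Step 8
Reactants: 12 rac-(5E)-2-bromohepta-1,5-dien-4-ol
Product: 13 (4S,5E)-2-bromohepta-1,5-dien-4-ol
Conditions: Ti(OiPr)4 (10 mol %), D-(−)-diisopropyl tartrate (15 mol %), t-BuOOH (0.6 equiv), 4 Å MS, CH2Cl2, −20 °C
Reagents that add atoms: none
Why: Sharpless kinetic resolution; with the (S,S)-tartrate the (R)-alcohol is epoxidised much faster, so the (S)-alcohol is recovered in high ee at about 55–60 % conversion, which sets C8.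

Step 9
Reactants: 13 (4S,5E)-2-bromohepta-1,5-dien-4-ol; 14 2-(bromomethyl)acrylic acid
Product: 15 (4S,5E)-2-bromohepta-1,5-dien-4-yl 2-(bromomethyl)prop-2-enoate
Conditions: DCC, DMAP (5 mol %), CH2Cl2, 0 °C
Reagents that add atoms: none
Why: Steglich esterification acylates oxygen without touching the carbinol centre; low DMAP loading at 0 °C limits attack on the allylic bromide.

Step 10
Reactants: 15 (4S,5E)-2-bromohepta-1,5-dien-4-yl 2-(bromomethyl)prop-2-enoate
Product: 16 (5S)-3-(bromomethyl)-5-(2-bromoprop-2-en-1-yl)furan-2(5H)-one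
Conditions: second-generation Grubbs catalyst RuCl2(=CHPh)(PCy3)(H2IMes) (5 mol %), CH2Cl2, 40 °C
Reagents that add atoms: none
Why: Ring-closing metathesis; the carbene loads on the propenyl group and closes onto the acrylate to give the five-membered butenolide with loss of propene, while the 2-bromoalkene is inert.

**Fragment union and endgame**

Step 11
Reactants: 16 (5S)-3-(bromomethyl)-5-(2-bromoprop-2-en-1-yl)furan-2(5H)-one; 8 (2E)-6-{[tert-butyl(dimethyl)silyl]oxy}-3-methylhex-2-enal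
Product: 18 (4S,5S)-5-(2-bromoprop-2-en-1-yl)-4-[(1R,2E)-6-{[tert-butyl(dimethyl)silyl]oxy}-1-hydroxy-3-methylhex-2-en-1-yl]-3-methylideneoxolan-2-one, via butenolide allylzinc bromide 17 (not isolated)
Conditions: Zn dust (3 equiv), THF/sat. aq. NH4Cl, 0 °C to rt
Reagents that add atoms: zinc, [Zn]
Why: Barbier-type carbonyl allylation; the allylzinc adds through its ring γ-carbon in a chair Zimmerman–Traxler transition state on the face opposite the C8 side chain, so C7 is set trans to C8 and C6 anti to C7 (the ring-locked allyl unit behaves like an E-crotyl reagent).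

Step 12
Reactants: 18 (4S,5S)-5-(2-bromoprop-2-en-1-yl)-4-[(1R,2E)-6-{[tert-butyl(dimethyl)silyl]oxy}-1-hydroxy-3-methylhex-2-en-1-yl]-3-methylideneoxolan-2-one
Product: 19 (4S,5S)-5-(2-bromoprop-2-en-1-yl)-4-{(S)-hydroxy[(2R,3R)-3-(3-{[tert-butyl(dimethyl)silyl]oxy}propyl)-3-methyloxiran-2-yl]methyl}-3-methylideneoxolan-2-one
Conditions: mCPBA (1.1 equiv), NaHCO3, CH2Cl2, 0 °C
Reagents that add atoms: 3-chloroperoxybenzoic acid, O=C(OO)c1cccc(Cl)c1
Why: Hydroxyl-directed (Henbest) Prilezhaev epoxidation; allylic 1,3-strain from the C15 methyl holds C6–H in the alkene plane, so the peracid is delivered syn to the OH and gives the threo (4R,5R) epoxide, while the bromoalkene and the methylene lactone are too electron-poor to react.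

Step 13
Reactants: 19 (4S,5S)-5-(2-bromoprop-2-en-1-yl)-4-{(S)-hydroxy[(2R,3R)-3-(3-{[tert-butyl(dimethyl)silyl]oxy}propyl)-3-methyloxiran-2-yl]methyl}-3-methylideneoxolan-2-one; 20 angelic acid; 21 2,4,6-trichlorobenzoyl chloride
Product: 23 (S)-[(2S,3R)-2-(2-bromoprop-2-en-1-yl)-4-methylidene-5-oxooxolan-3-yl][(2R,3R)-3-(3-{[tert-butyl(dimethyl)silyl]oxy}propyl)-3-methyloxiran-2-yl]methyl (2Z)-2-methylbut-2-enoate, via angelic 2,4,6-trichlorobenzoic anhydride 22 (not isolated)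
Conditions: 20, 21, Et3N, toluene, rt; then 19, 75 °C
Reagents that add atoms: none
Why: Yamaguchi-type mixed-anhydride acylation without DMAP; the alcohol attacks the unhindered angeloyl carbonyl and the Z geometry is kept, with no change at C6.

Step 14
Reactants: 23 (S)-[(2S,3R)-2-(2-bromoprop-2-en-1-yl)-4-methylidene-5-oxooxolan-3-yl][(2R,3R)-3-(3-{[tert-butyl(dimethyl)silyl]oxy}propyl)-3-methyloxiran-2-yl]methyl (2Z)-2-methylbut-2-enoate
Product: 24 (S)-[(2S,3R)-2-(2-bromoprop-2-en-1-yl)-4-methylidene-5-oxooxolan-3-yl][(2R,3R)-3-(3-hydroxypropyl)-3-methyloxiran-2-yl]methyl (2Z)-2-methylbut-2-enoate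
Conditions: Bu4NF/AcOH (1:1), THF, 0 °C to rt; used at once
Reagents that add atoms: none
Why: Fluoride desilylation; the acetic acid buffer protects the methylene lactone and angelate from basic fluoride and is too weak to trigger 5-exo opening of the epoxide by the new alcohol.

Step 15
Reactants: 24 (S)-[(2S,3R)-2-(2-bromoprop-2-en-1-yl)-4-methylidene-5-oxooxolan-3-yl][(2R,3R)-3-(3-hydroxypropyl)-3-methyloxiran-2-yl]methyl (2Z)-2-methylbut-2-enoate
Product: 25 (S)-[(2S,3R)-2-(2-bromoprop-2-en-1-yl)-4-methylidene-5-oxooxolan-3-yl][(2R,3R)-3-methyl-3-(3-oxopropyl)oxiran-2-yl]methyl (2Z)-2-methylbut-2-enoate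
Conditions: Dess–Martin periodinane, NaHCO3, CH2Cl2, 0 °C
Reagents that add atoms: none
Why: Dess–Martin oxidation of the primary alcohol to the aldehyde under buffered, near-neutral conditions that spare the epoxide, esters and alkenes.

Step 16
Reactants: 25 (S)-[(2S,3R)-2-(2-bromoprop-2-en-1-yl)-4-methylidene-5-oxooxolan-3-yl][(2R,3R)-3-methyl-3-(3-oxopropyl)oxiran-2-yl]methyl (2Z)-2-methylbut-2-enoate
Product: 27 (1RS,4R,5R,6S,7R,8S)-4,5-epoxy-1-hydroxy-6-[(2Z)-2-methylbut-2-enoyloxy]germacra-10(14),11(13)-dien-12,8-olide (both C1 epimers), via alkenylchromium dichloride 26 (not isolated)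
Conditions: CrCl2 (10 equiv), NiCl2 (0.2 equiv), degassed DMSO/THF, rt, 2 mM, syringe-pump addition
Reagents that add atoms: chromium dichloride, Cl[Cr]Cl
Why: Nozaki–Hiyama–Kishi reaction; nickel activates the alkenyl bromide, the alkenylchromium adds only to the aldehyde, and high dilution favours closure of the ten-membered ring. C1 is not controlled here and is corrected in steps 17–18.

Step 17
Reactants: 27 (1RS,4R,5R,6S,7R,8S)-4,5-epoxy-1-hydroxy-6-[(2Z)-2-methylbut-2-enoyloxy]germacra-10(14),11(13)-dien-12,8-olide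
Product: 28 (4R,5R,6S,7R,8S)-4,5-epoxy-6-[(2Z)-2-methylbut-2-enoyloxy]-1-oxogermacra-10(14),11(13)-dien-12,8-olide
Conditions: Dess–Martin periodinane, NaHCO3, CH2Cl2, 0 °C
Reagents that add atoms: none
Why: Dess–Martin oxidation converges both C1 epimers to one enone; it is used directly because of its Michael reactivity.

Step 18
Reactants: 28 (4R,5R,6S,7R,8S)-4,5-epoxy-6-[(2Z)-2-methylbut-2-enoyloxy]-1-oxogermacra-10(14),11(13)-dien-12,8-olide
Product: 29 CNP0104965.3, (1S,4R,5R,6S,7R,8S)-4,5-epoxy-1-hydroxy-6-[(2Z)-2-methylbut-2-enoyloxy]germacra-10(14),11(13)-dien-12,8-olide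
Conditions: (R)-2-methyl-CBS-oxazaborolidine (1.0 equiv), catecholborane (1.5 equiv), toluene, −78 °C
Reagents that add atoms: none
Why: Corey–Bakshi–Shibata reduction; the alkenyl carbon C10 acts as the large group and C2 as the small one, so the (R)-catalyst gives the (1S)-alcohol by 1,2-reduction, and catecholborane at −78 °C leaves the alkenes, lactone, ester and epoxide alone.

**Compound list**
1 | geranyl acetate | CC(=O)OC/C=C(\C)CCC=C(C)C | starting material
2 | (2E)-5-(3,3-dimethyloxiran-2-yl)-3-methylpent-2-en-1-yl acetate (racemic) | CC(=O)OC/C=C(\C)CCC1OC1(C)C | intermediate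
3 | (2E)-6,7-dihydroxy-3,7-dimethyloct-2-en-1-yl acetate (racemic) | CC(=O)OC/C=C(\C)CCC(O)C(C)(C)O | intermediate
4 | (2E)-3-methyl-6-oxohex-2-en-1-yl acetate | CC(=O)OC/C=C(\C)CCC=O | intermediate
5 | (2E)-6-hydroxy-3-methylhex-2-en-1-yl acetate | CC(=O)OC/C=C(\C)CCCO | intermediate
6 | (2E)-6-{[tert-butyl(dimethyl)silyl]oxy}-3-methylhex-2-en-1-yl acetate | CC(=O)OC/C=C(\C)CCCO[Si](C)(C)C(C)(C)C | intermediate
7 | (2E)-6-{[tert-butyl(dimethyl)silyl]oxy}-3-methylhex-2-en-1-ol | OC/C=C(\C)CCCO[Si](C)(C)C(C)(C)C | intermediate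
8 | (2E)-6-{[tert-butyl(dimethyl)silyl]oxy}-3-methylhex-2-enal | O=C/C=C(\C)CCCO[Si](C)(C)C(C)(C)C | intermediate
9 | (E)-crotonaldehyde | C/C=C/C=O | starting material
10 | 2,3-dibromopropene | C=C(Br)CBr | starting material
11 | bis(2-bromoprop-2-en-1-yl)tin dibromide | C=C(Br)C[Sn](Br)(Br)CC(Br)=C | intermediate
12 | rac-(5E)-2-bromohepta-1,5-dien-4-ol | C/C=C/C(O)CC(Br)=C | intermediate
13 | (4S,5E)-2-bromohepta-1,5-dien-4-ol | C/C=C/[C@@H](O)CC(Br)=C | intermediate
14 | 2-(bromomethyl)acrylic acid | OC(=O)C(=C)CBr | starting material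
15 | (4S,5E)-2-bromohepta-1,5-dien-4-yl 2-(bromomethyl)prop-2-enoate | C/C=C/[C@@H](OC(=O)C(=C)CBr)CC(Br)=C | intermediate
16 | (5S)-3-(bromomethyl)-5-(2-bromoprop-2-en-1-yl)furan-2(5H)-one | BrCC1=C[C@H](CC(Br)=C)OC1=O | intermediate
17 | {[(5S)-5-(2-bromoprop-2-en-1-yl)-2-oxo-2,5-dihydrofuran-3-yl]methyl}zinc bromide | Br[Zn]CC1=C[C@H](CC(Br)=C)OC1=O | intermediate
18 | (4S,5S)-5-(2-bromoprop-2-en-1-yl)-4-[(1R,2E)-6-{[tert-butyl(dimethyl)silyl]oxy}-1-hydroxy-3-methylhex-2-en-1-yl]-3-methylideneoxolan-2-one | C=C1C(=O)O[C@@H](CC(Br)=C)[C@@H]1[C@H](O)/C=C(\C)CCCO[Si](C)(C)C(C)(C)C | intermediate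
19 | (4S,5S)-5-(2-bromoprop-2-en-1-yl)-4-{(S)-hydroxy[(2R,3R)-3-(3-{[tert-butyl(dimethyl)silyl]oxy}propyl)-3-methyloxiran-2-yl]methyl}-3-methylideneoxolan-2-one | C=C1C(=O)O[C@@H](CC(Br)=C)[C@@H]1[C@H](O)[C@H]2O[C@]2(C)CCCO[Si](C)(C)C(C)(C)C | intermediate
20 | angelic acid, (2Z)-2-methylbut-2-enoic acid | C/C=C(/C)C(=O)O | starting material
21 | 2,4,6-trichlorobenzoyl chloride | O=C(Cl)c1c(Cl)cc(Cl)cc1Cl | starting material
22 | (2Z)-2-methylbut-2-enoic 2,4,6-trichlorobenzoic anhydride | C/C=C(/C)C(=O)OC(=O)c1c(Cl)cc(Cl)cc1Cl | intermediate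
23 | (S)-[(2S,3R)-2-(2-bromoprop-2-en-1-yl)-4-methylidene-5-oxooxolan-3-yl][(2R,3R)-3-(3-{[tert-butyl(dimethyl)silyl]oxy}propyl)-3-methyloxiran-2-yl]methyl (2Z)-2-methylbut-2-enoate | C=C1C(=O)O[C@@H](CC(Br)=C)[C@@H]1[C@H](OC(=O)/C(C)=C\C)[C@H]2O[C@]2(C)CCCO[Si](C)(C)C(C)(C)C | intermediate
24 | (S)-[(2S,3R)-2-(2-bromoprop-2-en-1-yl)-4-methylidene-5-oxooxolan-3-yl][(2R,3R)-3-(3-hydroxypropyl)-3-methyloxiran-2-yl]methyl (2Z)-2-methylbut-2-enoate | C=C1C(=O)O[C@@H](CC(Br)=C)[C@@H]1[C@H](OC(=O)/C(C)=C\C)[C@H]2O[C@]2(C)CCCO | intermediate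
25 | (S)-[(2S,3R)-2-(2-bromoprop-2-en-1-yl)-4-methylidene-5-oxooxolan-3-yl][(2R,3R)-3-methyl-3-(3-oxopropyl)oxiran-2-yl]methyl (2Z)-2-methylbut-2-enoate | C=C1C(=O)O[C@@H](CC(Br)=C)[C@@H]1[C@H](OC(=O)/C(C)=C\C)[C@H]2O[C@]2(C)CCC=O | intermediate
26 | alkenylchromium dichloride derived from 25 (Cr in place of Br at C10) | C=C1C(=O)O[C@@H](CC(=C)[Cr](Cl)Cl)[C@@H]1[C@H](OC(=O)/C(C)=C\C)[C@H]2O[C@]2(C)CCC=O | intermediate
27 | (1RS,4R,5R,6S,7R,8S)-4,5-epoxy-1-hydroxy-6-[(2Z)-2-methylbut-2-enoyloxy]germacra-10(14),11(13)-dien-12,8-olide (C1 epimers) | C=C1C(=O)O[C@H]2CC(=C)C(O)CC[C@@]3(C)O[C@@H]3[C@@H](OC(=O)/C(C)=C\C)[C@H]12 | intermediate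
28 | (4R,5R,6S,7R,8S)-4,5-epoxy-6-[(2Z)-2-methylbut-2-enoyloxy]-1-oxogermacra-10(14),11(13)-dien-12,8-olide | C=C1C(=O)O[C@H]2CC(=C)C(=O)CC[C@@]3(C)O[C@@H]3[C@@H](OC(=O)/C(C)=C\C)[C@H]12 | intermediate
29 | CNP0104965.3, (1S,4R,5R,6S,7R,8S)-4,5-epoxy-1-hydroxy-6-[(2Z)-2-methylbut-2-enoyloxy]germacra-10(14),11(13)-dien-12,8-olide | C=C1C(=O)O[C@H]2CC(=C)[C@@H](O)CC[C@@]3(C)O[C@@H]3[C@@H](OC(=O)/C(C)=C\C)[C@H]12 | target

**Totals**
Total step count: 18. Longest linear sequence: 14 steps (steps 1–6, then 11–18).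

**Three steps most likely to fail**

Step 13 (angeloylation). The C6 hydroxyl is hindered, angelates isomerise easily to tiglates, and heating the free hydroxy lactone could cause translactonisation to the 6,12-olide. The fallback sets out from 19 and builds the Z-alkene on the ester instead of transferring it. 19 is acylated at room temperature with 2-[bis(2,2,2-trifluoroethoxy)phosphoryl]propanoic acid (N,N'-diisopropylcarbodiimide, cat. DMAP, CH2Cl2) to give the phosphonopropanoate ester F1. A Still–Gennari olefination of F1 with acetaldehyde (KN(SiMe3)2, 18-crown-6, THF, −78 °C) then gives the (Z)-2-methylbut-2-enoate and comes back to the route at 23.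

Step 16 (NHK macrocyclisation). Oxidative addition of the 2-bromoalkene may be too slow at high dilution, the ring is strained, and the epoxide is exposed to Lewis-acidic chromium salts. The fallback sets out from 23 and changes the ring-closing partner to an alkenyl iodide. Pd(PPh3)4 and hexamethylditin in toluene at 90 °C give the alkenylstannane F2, and iodine in CH2Cl2 at 0 °C gives the alkenyl iodide F3. Bu4NF/AcOH then gives the iodo alcohol F4, and Dess–Martin oxidation gives the iodo aldehyde F5. F5 is cyclised with CrCl2/NiCl2 in DMSO at high dilution and comes back to the route at 27.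

Step 18 (CBS reduction). The conformation of the ten-membered enone may override catalyst control, and conjugate reduction is possible. The fallback sets out from 27 and replaces oxidation–reduction by inversion. The C1 epimers of 27 are separated by chromatography; the (1S)-epimer is 29 itself. The (1R)-epimer is treated with formic acid, PPh3 and diisopropyl azodicarboxylate (THF, 0 °C) to give the inverted (1S)-formate F6. Brief methanolysis of F6 (KHCO3, MeOH, 0 °C) comes back to the route at 29.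

**Further compounds**
F1 | step 13 | (S)-[(2S,3R)-2-(2-bromoprop-2-en-1-yl)-4-methylidene-5-oxooxolan-3-yl][(2R,3R)-3-(3-{[tert-butyl(dimethyl)silyl]oxy}propyl)-3-methyloxiran-2-yl]methyl 2-[bis(2,2,2-trifluoroethoxy)phosphoryl]propanoate (epimers at the phosphonate carbon) | C=C1C(=O)O[C@@H](CC(Br)=C)[C@@H]1[C@H](OC(=O)C(C)P(=O)(OCC(F)(F)F)OCC(F)(F)F)[C@H]2O[C@]2(C)CCCO[Si](C)(C)C(C)(C)C
F2 | step 16 | (S)-[(2S,3R)-4-methylidene-5-oxo-2-[2-(trimethylstannyl)prop-2-en-1-yl]oxolan-3-yl][(2R,3R)-3-(3-{[tert-butyl(dimethyl)silyl]oxy}propyl)-3-methyloxiran-2-yl]methyl (2Z)-2-methylbut-2-enoate | C=C1C(=O)O[C@@H](CC(=C)[Sn](C)(C)C)[C@@H]1[C@H](OC(=O)/C(C)=C\C)[C@H]2O[C@]2(C)CCCO[Si](C)(C)C(C)(C)C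
F3 | step 16 | (S)-[(2S,3R)-2-(2-iodoprop-2-en-1-yl)-4-methylidene-5-oxooxolan-3-yl][(2R,3R)-3-(3-{[tert-butyl(dimethyl)silyl]oxy}propyl)-3-methyloxiran-2-yl]methyl (2Z)-2-methylbut-2-enoate | C=C1C(=O)O[C@@H](CC(I)=C)[C@@H]1[C@H](OC(=O)/C(C)=C\C)[C@H]2O[C@]2(C)CCCO[Si](C)(C)C(C)(C)C
F4 | step 16 | (S)-[(2S,3R)-2-(2-iodoprop-2-en-1-yl)-4-methylidene-5-oxooxolan-3-yl][(2R,3R)-3-(3-hydroxypropyl)-3-methyloxiran-2-yl]methyl (2Z)-2-methylbut-2-enoate | C=C1C(=O)O[C@@H](CC(I)=C)[C@@H]1[C@H](OC(=O)/C(C)=C\C)[C@H]2O[C@]2(C)CCCO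
F5 | step 16 | (S)-[(2S,3R)-2-(2-iodoprop-2-en-1-yl)-4-methylidene-5-oxooxolan-3-yl][(2R,3R)-3-methyl-3-(3-oxopropyl)oxiran-2-yl]methyl (2Z)-2-methylbut-2-enoate | C=C1C(=O)O[C@@H](CC(I)=C)[C@@H]1[C@H](OC(=O)/C(C)=C\C)[C@H]2O[C@]2(C)CCC=O
F6 | step 18 | (1S,4R,5R,6S,7R,8S)-4,5-epoxy-1-formyloxy-6-[(2Z)-2-methylbut-2-enoyloxy]germacra-10(14),11(13)-dien-12,8-olide | C=C1C(=O)O[C@H]2CC(=C)[C@@H](OC=O)CC[C@@]3(C)O[C@@H]3[C@@H](OC(=O)/C(C)=C\C)[C@H]12
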